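All runs come from a simulation for substances that don't exist; scatter was added.

Percent of the starting material charged is our unit, so that starting material, cross product, target and over-reaction product add up to 100 within the scatter, and on a repeat of these flasks the sum to watch is target plus over-reaction product.

| setting | maple | larch | summer | autumn |
|---|---|---|---|---|
| starting material | 0.20 M | 0.20 M | 0.20 M | 0.20 M |
| partner | 0.070 M | 0.11 M | 0.140 M | 0.140 M |
| second substrate | 0.20 M | 0.20 M | 0.200 M | 0.200 M |
| remark | run made earlier | run made earlier |  |  |
| time |  |  | 4.0 min | 5.0 min |

| run | time / min | cross product / % | target / % | starting material / % | over-reaction product / % |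
|---|---|---|---|---|---|
| maple | 0.500 | 14.4 | 5.8 | 79.0 | 0.6 |
| maple | 1.00 | 24.7 | 7.1 | 67.0 | 1.3 |
| maple | 1.50 | 31.5 | 6.3 | 59.3 | 2.4 |
| maple | 2.50 | 42.1 | 5.6 | 49.0 | 3.3 |
| maple | 3.00 | 45.8 | 4.3 | 45.4 | 4.1 |
| maple | 4.00 | 52.0 | 3.5 | 38.9 | 5.6 |
| larch | 0.200 | 6.7 | 5.9 | 87.5 | 0.5 |
| larch | 0.667 | 17.1 | 10.4 | 70.9 | 0.8 |
| larch | 1.00 | 22.8 | 10.9 | 64.5 | 2.2 |
| larch | 1.50 | 29.4 | 10.4 | 57.0 | 3.3 |
| larch | 2.50 | 38.2 | 8.6 | 47.8 | 5.2 |
| larch | 3.00 | 42.0 | 7.4 | 43.9 | 6.7 |
| larch | 4.00 | 47.4 | 5.7 | 38.3 | 7.7 |

(standard deviation of a reading: 0.3 percentage points)

* which of these there is most of at the end, counted by the starting material in it, summer (cross product / over-reaction product / target / starting material)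
* which of these there is most of at the end, counted by the starting material in it, autumn (cross product / over-reaction product / target / starting material)
* amount of the one of these that there is most of at the end, in percent of the starting material charged, summer
* amount of the one of these that there is most of at the end, in percent of the starting material charged, autumn

- the analysis behind the earlier runs scatters by 0.3 percentage points, standard deviation
- steps that have been proposed: starting material + partner -> target; second substrate + partner -> second product; starting material + second substrate -> cross product; target -> over-reaction product; 2 partner -> homo dimer; partner -> decomposed reagent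

In the larch run that sum reads 13.8% after 2.50 min and 13.4% after 4.00 min, so within the scatter these readings show no further rise. Counted per partner charged, its last reading is 0.260 in the maple run and 0.244 in the larch run, and the mean of these readings, 0.252, is our capture share φ, taken with starting material and second substrate at 0.20 M each. Summer and autumn keep those charges and carry 0.140 M of partner, so we expect the sum to stand at 17.6% in both flasks.

The forecast names cross product in summer at 44.2% and cross product in autumn at 47.9%, on a plateau of its own near 17.6, of which it says “That scales with partner charged”.

The flasks give cross product at 44.3% in summer and cross product at 48.4% in autumn.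

    starting material + partner → target (k = 0.0650 M⁻¹ s⁻¹)
    second substrate + partner → second product (k = 0.0964 M⁻¹ s⁻¹)
    starting material + second substrate → cross product (k = 0.0321 M⁻¹ s⁻¹)
    target → over-reaction product (k = 0.00407 s⁻¹)
    2 partner → homo dimer (k = 0.0125 M⁻¹ s⁻¹)
    partner → decomposed reagent (k = 0.0147 s⁻¹)

In summer the sum stands at 17.6% with 0.0520% of the charged partner, the limiting reagent, still free, and the turning of target into over-reaction product moves cross product by nothing. Autumn's 34% of starting material and our 17.6% leave 48.4% for cross product.

For the neighbour flask, summer with 0.084 M of partner, φ gives a sum of 10.6%; computed, it holds 10.8%, beside 38.8% of starting material and 50.4% of cross product.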